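Q is the catalyst and Z, the limiting reagent, is fed over 5.0 h, ending as J and L.

the same everywhere: Q 0.5 mol%
- dawn: Z 17 mM (fed, over 5.0 h); run made earlier
- noon: Z 38 mM (fed, over 5.0 h); run made earlier
- flask: Z 25 mM (fed, over 5.0 h); time 5.0 d

- dawn (time / d: J / %, L / %): 0.500: 21.5, 3.5; 1.04: 40.3, 16.6; 1.67: 51.3, 28.1; 2.08: 53.9, 32.3; 2.50: 56.3, 38.3; 3.00: 58.4, 38.2
- noon (time / d: J / %, L / %): 0.500: 34.8, 14.4; 1.04: 53.0, 33.8; 1.67: 56.8, 40.2; 2.08: 57.9, 41.6; 2.50: 59.2, 41.9; 3.00: 57.9, 42.0

(standard deviation of a reading: 1 percentage point)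

1. how much J the flask holds at 5.0 d, in percent of the Z charged
2. how much L the flask holds at 5.0 d, in percent of the Z charged

- percentages count the Z that a species holds: one L counts as two

Dawn and noon differ in their charge of Z, so their clocks need not match. But the loading of Q is the same, so Q rises with the charge. The flask reaches 125 mM·d at 5.0 d, where the exposure E, at this fixed loading of Q, is the charge of Z times the time. On this axis the runs roughly meet: dawn at 17.7 mM·d and noon at 19.0 mM·d read a J to L ratio of 2.43 and 2.42.

Noon's readings are flat by its last reading, at 114 mM·d, and the flask goes further. So the first answer is noon's end, with a J share of J + L of 58.0 %. Going round once more, dawn's last reading gives a higher share, 60.5 %, but its J and L sum to 96.6 %, so dawn's end may lie lower. The flask's charge lies between the two. My reckoning therefore puts J between 58.0 % and 60.5 %, with L making up the rest.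

The forecast gives J 58.8 % (57 % to 60.8 %) and L 40.8 % (38.8 % to 42.6 %), holding that “selectivity depends only weakly on concentration”.

The flask gives J 59.4 % and L 40.6 %.

    Z + Q ⇌ D (K = 36.0 M⁻¹, k = 11.0 M⁻¹ min⁻¹)
    D → Q + J (k = 0.560 min⁻¹)
    Z + J → L (k = 0.0250 M⁻¹ min⁻¹)

In the flask, counted forward, Z + Q → D uses Z 5.6 times as fast as Z + J → L at 0.608 d. At 5.00 d that ratio is still 3.7, with 0.024 % of the Z left. At 30 h the same flask has E = 31.2 mM·d and holds J 50.8 % and L 29.2 %. Dawn, at 28.4 mM·d, read J 51.3 % and L 28.1 %.

(The earlier runs and the new flask are simulated for an exercise, and the scatter is random.)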